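**The choice.** I must choose when to stop. The racemate of E and D takes up Q, which comes from the gas G. E gives X and D gives Ym, and Z forms on the way.

| setting | south-east | north-east | flask |
|---|---|---|---|
| E | 3.4 × 10⁻⁴ M | 7.5 × 10⁻⁴ M | 5.0 × 10⁻⁴ M |
| D | 3.4 × 10⁻⁴ M | 7.5 × 10⁻⁴ M | 5.0 × 10⁻⁴ M |
| G | 0.053 mM (held) | 0.053 mM (held) | 0.053 mM (held) |
| remark | run made earlier | run made earlier |  |
| time |  |  | 3.0 min |

| run | time / min | X / % | Ym / % | E / % |
|---|---|---|---|---|
| south-east | 0.250 | 8.1 | 3.7 | 33.6 |
| south-east | 0.333 | 7.9 | 6.8 | 31.9 |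
| south-east | 0.500 | 13.4 | 7.9 | 23.5 |
| south-east | 0.833 | 22.8 | 15.4 | 18.1 |
| south-east | 1.33 | 30.7 | 21.0 | 12.3 |
| south-east | 2.00 | 39.6 | 27.3 | 9.3 |
| south-east | 3.00 | 49.5 | 37.2 | 2.6 |
| north-east | 0.417 | 7.9 | 3.7 | 30.9 |
| north-east | 0.833 | 16.4 | 7.4 | 23.7 |
| north-east | 1.33 | 21.2 | 13.7 | 18.7 |
| north-east | 1.50 | 23.6 | 15.5 | 19.6 |
| north-east | 2.00 | 30.4 | 20.2 | 15.1 |
| north-east | 2.50 | 35.8 | 24.0 | 9.2 |
| north-east | 3.00 | 41.0 | 29.3 | 8.4 |

(standard deviation of a reading: 1 percentage point)

- excess of X over Ym in the product at 4.0 s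
- excess of X over Ym in the product at 3.0 min
- part of the E and D charged together that has reacted at 3.0 min

- Q is single-handed; E and D are mirror images of each other, charged as a racemate, each of them at the stated concentration
- at the start none of G is in solution
- what has gone into Z counts as reacted
- an excess is the difference of the two amounts in percent of their sum
- an excess is below zero if the other one leads
- the handed part of Q does not stay in what it makes, so the products of the two hands are mirror images too

**One ratio.** I carry the selectivity factor s, the rate of X over that of Ym at equal E and D. The earliest readings pooled, from both runs up to 0.833 min, give X 76.5 % and Ym 44.9 %, so I read s = 1.70. At 4.0 s, with E and D still about equal, the excess should be (s − 1)/(s + 1) = 26.0 %.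

**My reckoning.** At 3.0 min the earlier runs show excesses of 14.2 % and 16.6 %, so I take 15.4 %, less than the early value. Those runs then hold 86.7 % and 70.3 % as X and Ym together, so I keep the stop at 3.0 min. E there reads 5.50 % on average. D is not read, so I assume that Z feeds both hands alike, which puts D near s times E and the reacted part at 85.1 %.

**The flask.** The forecast gives 40 %, 16 % and 79 %, saying “extrapolation gives about 40%”.

    Q + D → Ym (k = 420 /M/s)
    E ⇌ Z (K = 0.970, k = 0.0180 /s)
    D ⇌ Z (K = 0.970, k = 0.0180 /s)
    Q ⇌ J (K = 9.80, k = 0.0180 /s)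
    Q + E → X (k = 720 /M/s)
    G ⇌ Q, rate k6*(csat - [Q]) (kL = 0.180 /s)

The flask gives 26.1 %, 16.2 % and 87.9 % reacted. At 3.00 min it holds E 4.92 % and D 7.17 %, and s times E over D gives 1.17, while Q goes to X 1.2 times as fast as to Ym. D and Z relax with a half-life of 0.316 min, shorter than the 3.0 min run, and Z still holds 8.31 %.

The data are calculated with made-up constants; the scatter is artificial.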